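The right-handed substrate is the slow one in the north-east run: at 0.500 d the left-handed product stands at 49.7% and the right-handed product at 7.4%, and the last reading of the right-handed product, at 2.50 d, is 47.8%.

| flask | left-handed substrate | right-handed substrate | solid reagent | protic impurity | remark | time |
|---|---|---|---|---|---|---|
| south-east | 0.50 M | 0.50 M | 3 equiv | 0.013 M | run made earlier |  |
| north-east | 0.50 M | 0.50 M | 3 equiv | 0.019 M | run made earlier |  |
| flask | 0.50 M | 0.50 M | 3.00 equiv | 0.0250 M |  | 4.0 d |

| run | time / d | left-handed product / % | right-handed product / % |
|---|---|---|---|
| south-east | 0.500 | 50.1 | 7.6 |
| south-east | 1.04 | 49.3 | 33.9 |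
| south-east | 1.25 | 50.2 | 40.2 |
| south-east | 2.08 | 49.9 | 47.0 |
| south-east | 2.50 | 49.8 | 47.2 |
| north-east | 0.500 | 49.7 | 7.4 |
| north-east | 1.04 | 49.8 | 34.6 |
| north-east | 1.25 | 49.8 | 39.4 |
| north-east | 2.08 | 50.2 | 47.3 |
| north-east | 2.50 | 49.6 | 47.8 |

(scatter of a reading: 0.3 percentage points)

* excess of left-handed product over right-handed product in the product at 2.0 h
* excess of left-handed product over right-handed product in the product at 4.0 d
* part of the left-handed substrate and right-handed substrate charged together that has reacted at 4.0 d

- partner is single-handed; left-handed substrate and right-handed substrate are mirror images of each other, charged as a racemate, each of them at the stated concentration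
- as a solid, counted per litre of solution: solid reagent
- what may be going on: 2 partner -> homo dimer; partner + right-handed substrate -> right-handed product; partner + protic impurity -> quenched reagent; solid reagent <-> partner; partner + left-handed substrate -> left-handed product
- at the start none of the solid reagent is in solution
- an excess is below zero if the other one leads
- the handed part of partner does not stay in what it makes, so the products of the two hands are mirror images too

At the bench we would count equivalents: reagent charged over what the two substrates and the impurity take, one partner each. For this flask that gives

count = 146%

Above 100%, the rule says, both substrates are consumed. But the north-east run, with a count of 147%, reads 97.4% product in total at 2.50 d.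

So we follow one partner molecule. Suppose it is not among those taken by the left-handed substrate or the impurity. It then reaches a fork between the right-handed substrate and the homo dimer. The north-east charges and that run's reading at 2.50 d give

leftover = 0.981 M

w = right-handed product / leftover = 48.7%

This w, the share of leftover partner that ends in right-handed product, is a reading. It moves the border of the rule: this flask needs the left-handed substrate plus the impurity plus the right-handed substrate divided by w, so

charged / needed = 0.967

That is less than one, so we take the reagent as the limiting reagent of this flask. Its leftover is 0.975 M, and with w held at the north-east reading we reckon 47.5% right-handed product and 97.5% reacted.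

The forecast gives an excess of 97% at 2.0 h, an excess of 2.7% at 4.0 d and 97.4% reacted at 4.0 d, and of the stall it says: “That points to the reagent being used up, most likely through dimerisation.”

The flask gives an excess of 92.1% at 2.0 h, an excess of 2.09% at 4.0 d and 98.0% reacted at 4.0 d.

    2 partner → homo dimer (k = 0.0170 /M/min)
    partner + right-handed substrate → right-handed product (k = 0.0160 /M/min)
    partner + protic impurity → quenched reagent (k = 0.550 /M/min)
    solid reagent ⇌ partner, rate k4*(cs4 - [partner]) while solid is left; crystals form when [partner] > cs4 (solubility = 0.230 M, k = 0.00410 /min)
    partner + left-handed substrate → left-handed product (k = 0.430 /M/min)

At 4.00 d this flask holds 48.0% right-handed product, so its own w is 49.2%. A neighbour flask charged with 1.80 equiv of solid reagent has a leftover of 0.375 M, and the north-east w gives it 18.3% right-handed product. It holds 28.4%, so its w is 75.7%, larger than the 48.7% read from the north-east run. That neighbour flask ends with 21.6% right-handed substrate unreacted, 78.4% reacted and an excess of 27.6%.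

All runs were computed with constants of no real substance, and the scatter is random.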